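**Retrosynthetic overview**
1. Ring C of the chrysoeriol unit is made first: ketone 1 and aldehyde 2 give chalcone 3, which is oxidatively cyclised to the tri-O-benzyl flavone 4.
2. Key disconnection is the C8–C3′ biaryl bond: aminophenol ester 5 is diazotised (6) to o-quinone diazide 7, whose rhodium carbenoid is electrophilic at the carbon ortho to the phenol oxygen (polarity reversed) and arylates C8–H of 4 to give biaryl 8.
3. Ring C of the apigenin unit is made last: O-benzylation (9), Claisen condensation with a second portion of 1 (β-diketone 10) and cyclodehydration give 11.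
4. Global hydrogenolysis of the six benzyl ethers gives target 12.

Assumption: the target SMILES has no stereocentre and no defined biaryl axis, so it is made as drawn without stereocontrol; ketone 1 is taken as a catalogue compound.

**Route**

Step 1
Reactants: 1 1-[2,4-bis(benzyloxy)-6-hydroxyphenyl]ethan-1-one; 2 4-(benzyloxy)-3-methoxybenzaldehyde
Product: 3 (E)-1-[2,4-bis(benzyloxy)-6-hydroxyphenyl]-3-[4-(benzyloxy)-3-methoxyphenyl]prop-2-en-1-one
Conditions: KOH (50% aq), EtOH–THF, rt, 36 h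
Reagents that add atoms: none
Why: Claisen–Schmidt aldol condensation of the acetophenone enolate with a non-enolisable aldehyde, with E1cB dehydration giving the thermodynamically favoured E-chalcone.

Step 2
Reactants: 3 the chalcone
Product: 4 5,7-bis(benzyloxy)-2-[4-(benzyloxy)-3-methoxyphenyl]-4H-chromen-4-one
Conditions: I2 (10 mol%), DMSO, 130 °C, 3 h
Reagents that add atoms: none
Why: Iodine-catalysed oxidative cyclisation of a 2′-hydroxychalcone (oxa-Michael closure, α-iodination, HI elimination, DMSO reoxidising HI) is the standard chalcone-to-flavone reaction and leaves benzyl and methyl ethers intact.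

Step 3
Reactants: 5 methyl 3-amino-4-hydroxybenzoate
Product: 7 methyl 3-diazo-4-oxocyclohexa-1,5-diene-1-carboxylate (o-quinone diazide), via diazonium chloride 6 (not isolated)
Conditions: NaNO2, 2 M HCl, 0 °C, 30 min; then NaHCO3 to pH 7–8, CH2Cl2 extraction, kept cold and dark, used as a solution
Reagents that add atoms: sodium nitrite, [Na+].[O-]N=O
Why: Diazotisation of an o-aminophenol followed by deprotonation gives the neutral o-quinone diazide, which the para ester stabilises enough for extraction and use in solution.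

Step 4
Reactants: 4 the tri-O-benzyl flavone (1.5 equiv, excess recovered); 7 the quinone diazide (1.0 equiv)
Product: 8 methyl 3-{5,7-bis(benzyloxy)-2-[4-(benzyloxy)-3-methoxyphenyl]-4-oxo-4H-chromen-8-yl}-4-hydroxybenzoate
Conditions: Rh2(esp)2 (2 mol%; Rh2[1,3-C6H4(CH2CMe2CO2)2]2), ClCH2CH2Cl, 60 °C, 7 added over 4 h, dark
Reagents that add atoms: none
Why: Proposed new method: the divalent rhodium carboxylate dimer extrudes N2 from 7 to give a metal-bound α-oxo (quinoid) carbene that is electrophilic at the carbon ortho to oxygen (an enolonium-type, polarity-reversed phenol), and C8 of 4 (ortho to 7-OBn and O1, para to 5-OBn, less hindered than C6 between two benzyloxy groups) attacks it as in electrophilic aromatic substitution, proton transfer then rearomatising both rings to the 2-hydroxybiaryl; the closest known reaction type is the dirhodium-catalysed intermolecular C–H arylation of electron-rich arenes with quinone diazides.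

Step 5
Reactants: 8 the biaryl phenol
Product: 9 methyl 4-(benzyloxy)-3-{5,7-bis(benzyloxy)-2-[4-(benzyloxy)-3-methoxyphenyl]-4-oxo-4H-chromen-8-yl}benzoate
Conditions: BnBr, K2CO3, DMF, 50 °C
Reagents that add atoms: benzyl bromide, BrCc1ccccc1
Why: Williamson etherification of the acidic para-ester phenol masks it, so the ester is not deactivated as a phenoxide in the Claisen step.

Step 6
Reactants: 9 the benzylated ester; 1 1-[2,4-bis(benzyloxy)-6-hydroxyphenyl]ethan-1-one (1.5 equiv)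
Product: 11 5,7-bis(benzyloxy)-8-{2-(benzyloxy)-5-[5,7-bis(benzyloxy)-4-oxo-4H-chromen-2-yl]phenyl}-2-[4-(benzyloxy)-3-methoxyphenyl]-4H-chromen-4-one, via β-diketone 10 (not isolated)
Conditions: LiN(SiMe3)2 (4.5 equiv), THF, −78 °C to rt; AcOH quench, concentrate; then TsOH·H2O (20 mol%), toluene, 90 °C
Reagents that add atoms: none
Why: Crossed Claisen condensation of the dilithio phenoxide-enolate of 1 with the non-enolisable ester is driven by deprotonation of β-diketone 10, and acid-catalysed cyclodehydration of this o-hydroxyaryl β-diketone closes the pyranone (Baker–Venkataraman-type flavone endgame).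

Step 7
Reactants: 11 the hexa-O-benzyl biflavone
Product: 12 8-[5-(5,7-dihydroxy-4-oxo-4H-chromen-2-yl)-2-hydroxyphenyl]-5,7-dihydroxy-2-(4-hydroxy-3-methoxyphenyl)-4H-chromen-4-one (target)
Conditions: H2 (1 atm), 10% Pd/C, THF–MeOH 1:1, rt
Reagents that add atoms: none
Why: Catalytic hydrogenolysis cleaves all six aryl benzyl ethers while the aryl methyl ether and the flavone C2=C3 bonds survive at 1 atm and room temperature.

**Compound list**
1 | 1-[2,4-bis(benzyloxy)-6-hydroxyphenyl]ethan-1-one | CC(=O)c1c(O)cc(OCc2ccccc2)cc1OCc1ccccc1 | starting material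
2 | 4-(benzyloxy)-3-methoxybenzaldehyde | COc1cc(C=O)ccc1OCc1ccccc1 | starting material
3 | (E)-1-[2,4-bis(benzyloxy)-6-hydroxyphenyl]-3-[4-(benzyloxy)-3-methoxyphenyl]prop-2-en-1-one | O=C(/C=C/c1ccc(OCc2ccccc2)c(OC)c1)c1c(O)cc(OCc2ccccc2)cc1OCc1ccccc1 | intermediate
4 | 5,7-bis(benzyloxy)-2-[4-(benzyloxy)-3-methoxyphenyl]-4H-chromen-4-one | COc1cc(-c2cc(=O)c3c(OCc4ccccc4)cc(OCc4ccccc4)cc3o2)ccc1OCc1ccccc1 | intermediate
5 | methyl 3-amino-4-hydroxybenzoate | COC(=O)c1ccc(O)c(N)c1 | starting material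
6 | 2-hydroxy-5-(methoxycarbonyl)benzenediazonium chloride (forms in the flask, not isolated) | COC(=O)c1ccc(O)c([N+]#N)c1.[Cl-] | intermediate
7 | methyl 3-diazo-4-oxocyclohexa-1,5-diene-1-carboxylate | COC(=O)C1=CC(=[N+]=[N-])C(=O)C=C1 | intermediate
8 | methyl 3-{5,7-bis(benzyloxy)-2-[4-(benzyloxy)-3-methoxyphenyl]-4-oxo-4H-chromen-8-yl}-4-hydroxybenzoate | COC(=O)c1ccc(O)c(c1)-c1c(OCc2ccccc2)cc(OCc2ccccc2)c2c(=O)cc(-c3ccc(OCc4ccccc4)c(OC)c3)oc12 | intermediate
9 | methyl 4-(benzyloxy)-3-{5,7-bis(benzyloxy)-2-[4-(benzyloxy)-3-methoxyphenyl]-4-oxo-4H-chromen-8-yl}benzoate | COC(=O)c1ccc(OCc2ccccc2)c(c1)-c1c(OCc2ccccc2)cc(OCc2ccccc2)c2c(=O)cc(-c3ccc(OCc4ccccc4)c(OC)c3)oc12 | intermediate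
10 | 1-[2,4-bis(benzyloxy)-6-hydroxyphenyl]-3-(4-(benzyloxy)-3-{5,7-bis(benzyloxy)-2-[4-(benzyloxy)-3-methoxyphenyl]-4-oxo-4H-chromen-8-yl}phenyl)propane-1,3-dione (forms in the flask, not isolated) | O=C(CC(=O)c1c(O)cc(OCc2ccccc2)cc1OCc1ccccc1)c1ccc(OCc2ccccc2)c(c1)-c1c(OCc2ccccc2)cc(OCc2ccccc2)c2c(=O)cc(-c3ccc(OCc4ccccc4)c(OC)c3)oc12 | intermediate
11 | 5,7-bis(benzyloxy)-8-{2-(benzyloxy)-5-[5,7-bis(benzyloxy)-4-oxo-4H-chromen-2-yl]phenyl}-2-[4-(benzyloxy)-3-methoxyphenyl]-4H-chromen-4-one | COc1cc(-c2cc(=O)c3c(OCc4ccccc4)cc(OCc4ccccc4)c(-c4cc(-c5cc(=O)c6c(OCc7ccccc7)cc(OCc7ccccc7)cc6o5)ccc4OCc4ccccc4)c3o2)ccc1OCc1ccccc1 | intermediate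
12 | 8-[5-(5,7-dihydroxy-4-oxo-4H-chromen-2-yl)-2-hydroxyphenyl]-5,7-dihydroxy-2-(4-hydroxy-3-methoxyphenyl)-4H-chromen-4-one (CNP0179340.0) | COc1cc(-c2cc(=O)c3c(O)cc(O)c(-c4cc(-c5cc(=O)c6c(O)cc(O)cc6o5)ccc4O)c3o2)ccc1O | target

**Totals**
Total step count: 7. Longest linear sequence: 6 steps (steps 1, 2, 4, 5, 6, 7); step 3 is the one-step side branch.

**Steps most likely to fail, with fallbacks**

Step 4 is the riskiest. The carbenoid could instead insert into benzylic C–H bonds, be trapped by the pyranone oxygen or by the phenol of 8, or give C6/C8 mixtures. The fallback sets out from 4 and comes back at 9, bypassing 7, 8 and step 5. Iodination of 4 with N-iodosuccinimide in DMF gives 5,7-bis(benzyloxy)-2-[4-(benzyloxy)-3-methoxyphenyl]-8-iodo-4H-chromen-4-one F1. In parallel, purchased methyl 3-bromo-4-hydroxybenzoate is O-benzylated (BnBr, K2CO3) to methyl 4-(benzyloxy)-3-bromobenzoate F2, which is borylated (B2pin2, Pd(dppf)Cl2, KOAc, dioxane, 90 °C) to methyl 4-(benzyloxy)-3-(4,4,5,5-tetramethyl-1,3,2-dioxaborolan-2-yl)benzoate F3. Suzuki–Miyaura coupling of F1 with F3 (Pd(OAc)2, SPhos, K3PO4, toluene–water, 90 °C) gives 9.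

Step 6 is next. The hindered, electron-rich benzoate may condense slowly, and the enolate might attack the existing flavone. The fallback sets out from 9 and comes back at 10. Saponification (LiOH, THF–water) gives 4-(benzyloxy)-3-{5,7-bis(benzyloxy)-2-[4-(benzyloxy)-3-methoxyphenyl]-4-oxo-4H-chromen-8-yl}benzoic acid F4. Steglich esterification of F4 with the phenol of 1 (EDC·HCl, DMAP, CH2Cl2) gives 2-acetyl-3,5-bis(benzyloxy)phenyl 4-(benzyloxy)-3-{5,7-bis(benzyloxy)-2-[4-(benzyloxy)-3-methoxyphenyl]-4-oxo-4H-chromen-8-yl}benzoate F5. Intramolecular Baker–Venkataraman acyl transfer (KOH, pyridine, 50 °C) then gives 10, which is cyclodehydrated with TsOH·H2O as in step 6 to give 11.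

Step 7 is third. Six benzyl ethers must go, partly debenzylated intermediates are poorly soluble, and the two C2=C3 bonds could be over-reduced. The fallback sets out from 11 and comes back at 12: Lewis-acid cleavage with BCl3 and pentamethylbenzene as benzyl-cation scavenger (CH2Cl2, −78 °C) replaces hydrogenolysis, sparing the alkenes and, at this temperature, the aryl methyl ether. It makes no new compound (F0).

**Further compounds**
F1 | step 4 | 5,7-bis(benzyloxy)-2-[4-(benzyloxy)-3-methoxyphenyl]-8-iodo-4H-chromen-4-one | COc1cc(-c2cc(=O)c3c(OCc4ccccc4)cc(OCc4ccccc4)c(I)c3o2)ccc1OCc1ccccc1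
F2 | step 4 | methyl 4-(benzyloxy)-3-bromobenzoate | COC(=O)c1ccc(OCc2ccccc2)c(Br)c1
F3 | step 4 | methyl 4-(benzyloxy)-3-(4,4,5,5-tetramethyl-1,3,2-dioxaborolan-2-yl)benzoate | COC(=O)c1ccc(OCc2ccccc2)c(c1)B1OC(C)(C)C(C)(C)O1
F4 | step 6 | 4-(benzyloxy)-3-{5,7-bis(benzyloxy)-2-[4-(benzyloxy)-3-methoxyphenyl]-4-oxo-4H-chromen-8-yl}benzoic acid | OC(=O)c1ccc(OCc2ccccc2)c(c1)-c1c(OCc2ccccc2)cc(OCc2ccccc2)c2c(=O)cc(-c3ccc(OCc4ccccc4)c(OC)c3)oc12
F5 | step 6 | 2-acetyl-3,5-bis(benzyloxy)phenyl 4-(benzyloxy)-3-{5,7-bis(benzyloxy)-2-[4-(benzyloxy)-3-methoxyphenyl]-4-oxo-4H-chromen-8-yl}benzoate | CC(=O)c1c(OC(=O)c2ccc(OCc3ccccc3)c(c2)-c2c(OCc3ccccc3)cc(OCc3ccccc3)c3c(=O)cc(-c4ccc(OCc5ccccc5)c(OC)c4)oc23)cc(OCc2ccccc2)cc1OCc1ccccc1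
F0 | step 7 | none | none
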